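The process chemist asked me what to change when violet is run again, and I answered from the charges and constants before any run was computed.

| setting | violet | grey | blue | green |
|---|---|---|---|---|
| starting material | 0.20 M | 0.20 M | 0.20 M | 0.20 M |
| reagent | 0.300 M | 0.300 M | 0.300 M | 0.300 M |
| protic impurity | 0.0100 M | 0.0100 M | 0.0100 M | 0.0100 M |
| temperature | 0 °C | −20 °C |  | −40 °C |
| time | 30 min | 30 min | 30 min | 30 min |
| remark |  |  | at −40 °C until 20 min, from then on at 0 °C |  |

- the flask that comes out highest in amount of target, in percent of the starting material charged, or "all alike" when all lie within 1.5 percentage points (violet / grey / blue / green / all alike)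
- target at the end, in percent of the starting material charged, violet
- target at the end, in percent of the starting material charged, grey
- target at the end, in percent of the starting material charged, blue
- target at the end, in percent of the starting material charged, green

    starting material + reagent ⇌ target (K1 = 49 M⁻¹, k1 = 0.059 M⁻¹ s⁻¹, Ea1 = 42.0 kJ mol⁻¹, ΔH1 = 37.0 kJ mol⁻¹)
    starting material + reagent ⇌ isomer of the product (K2 = 9.1 M⁻¹, k2 = 0.031 M⁻¹ s⁻¹, Ea2 = 42.0 kJ mol⁻¹, ΔH2 = 10.0 kJ mol⁻¹)
    starting material + protic impurity → quenched substrate (k3 = 1.4 M⁻¹ s⁻¹, Ea3 = 41.0 kJ mol⁻¹)
    starting material + target → side product (k4 = 0.045 M⁻¹ s⁻¹, Ea4 = 36.0 kJ mol⁻¹)
    (constants at −20 °C)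

- percent here means starting material units held: one side product counts as two
- constants are those at −20 °C; use the activation energies and enthalpies for any other temperature

1. I began with the loss of target. It goes through the side-product step, which is first order in free starting material, so I needed c(starting material) throughout the run.

2. Against the full reagent charge, a free molecule of starting material lasts about 56.5 s at −20 °C, far shorter than the 30 min run, and step 1 speeds up by a factor of 24 from the coldest flask to the hottest. So in violet I treated target as the resting state, with c(starting material) = c(target) / (K · c(reagent)), where K is the equilibrium constant of the target step.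

3. I counted each side-product event as costing two units of target: the one it consumes and the one that released the starting material. The loss of target is then second order in target and inverse in reagent. So 1/c(target) climbs in a straight line, with a slope I called the erosion constant: twice the rate constant of the side-product step, divided by K and by c(reagent).

4. I used the ratio of that rate constant to K as given at −20 °C for violet, because the activation energy and the enthalpy involved differ by 1.00 kJ mol⁻¹, far less than either. The impurity cost 0.0100 M of starting material. I took the rest as ending up as side product, which holds one reagent per two starting material, and so used c(reagent) = 0.205 M for the whole run as an estimate.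

5. That gave an erosion constant of 0.00896 M⁻¹ s⁻¹. Taking that rest as target at the start, so 1/c(target) = 5.26 M⁻¹, my reckoning ended at c(target) = 0.0467 M, which is 23.4% of the charge.

6. Reagent stands in the denominator, so I decided to keep the temperature and time of violet and raise the reagent charge.

The forecast named blue as highest, with 22% for violet, 25% for grey, 30% for blue and 22% for green, on the ground that “the short warm period limits erosion”.

Violet gave 22.2% against my 23.4%, and blue came out highest at 32.1%, with grey at 23.5% and green at 22.8%. Violet held 70.7% as side product at 30.0 min. Carrying the same erosion constant on from the target violet held then, I reckoned 2.98% at 300 min, and the flask held 3.32%.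

For the neighbour of violet charged with 0.75 M of reagent, the erosion constant falls to 0.00280 M⁻¹ s⁻¹, which gives 48.5% of target at 30 min. The computed flask gave 45.8%, with 45.7% as side product.

Its constants are those of an exercise; the flask was simulated.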